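A small charge of substrate, fed at a steady rate into the stirred flask, gave target that rose with the feed. I wanted to know where that rise stops in birch, the flask asked about, and what stays.

in all of them: substrate 0.020 M (fed, over 25 min)

|  | salt in the second phase | spent carrier | remark | time | volume of the second phase over the first |
|---|---|---|---|---|---|
| birch | 0.036 M | 3.6 mM | the very flask that is asked about, followed so far |  |  |
| cedar | 0.036 M | 7.2 mM | run made earlier |  |  |
| flask | 0.0360 M | 3.6 mM |  | 15 h | 1.0 |

birch run (percent of the substrate charged)

| time / min | target / % |
|---|---|
| 6.00 | 2.5 |
| 8.00 | 6.8 |
| 12.0 | 10.1 |
| 20.0 | 15.5 |
| 30.0 | 21.2 |
| 50.0 | 18.9 |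
| 80.0 | 19.6 |

cedar run (percent of the substrate charged)

| time / h | target / % |
|---|---|
| 1.50 | 18.2 |
| 3.00 | 16.7 |
| 5.00 | 17.8 |
| 6.00 | 18.0 |
| 8.00 | 16.1 |
| 10.0 | 18.8 |

(scatter of a reading: 1 percentage point)

* the moment within 15 h at which there is most target
* the amount of target, in percent of the substrate charged, at that time
* the first time at which target reaches 11%, in the same percent

- charges count per volume of the first phase; a concentration in a rate is the amount of a species over the volume of its own phase; every rate counts per litre of the first phase
- the earlier runs hold the two phases in the same ratio of volumes as the flask asked about
- percentages count the whole charge, also what has not yet gone in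

I read the runs as two extreme versions of one flask. Cedar, with twice the spent carrier, shows a version that has stopped changing by its first reading. I replaced its curve by its mean, 17.6%, and called this the resting share: the fraction of the charge that stays target once a flask stops changing. That replacement cost little, for cedar's later readings average 0.067 percentage points above its earlier ones, against a scatter of 1 point. The other extreme keeps what birch shows at its top reading, 21.2% at 30.0 min. Birch's later readings, 18.9% and 19.6%, stand between the two. So I expected birch to peak near that top reading, soon after the feed ended, and then sink to the resting share, taking spent carrier to change the pace and not the level.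

The forecast put the top at 20% at 0.45 h and the crossing of 11% at 0.23 h, and held that “the target neither decays nor grows detectably”. On that last point my curve differed, since it falls after the top.

The flask gave a top of 22.1% at 0.536 h and reached 11% at 0.222 h.

    spent carrier + salt in the second phase ⇌ fresh carrier + spent salt in the second phase (K = 0.220, k = 1300 L mol⁻¹ min⁻¹)
    target + fresh carrier ⇌ isomer of the product + fresh carrier, rate k2*[target]*[fresh carrier] forward; the back reaction follows from the equilibrium constant (K = 4.90, k = 140 L mol⁻¹ min⁻¹)
    substrate + fresh carrier → target + spent carrier (k = 59.0 L mol⁻¹ min⁻¹)

The resting share gave this flask 17.6% of the charge at the end, and it holds 16.9% at 15.0 h. The largest single effect on the top is the turning of target into isomer of the product, both ways: the run without it reaches 100% instead of 22.1%. At the end of this flask the relaxation half-life of that exchange, both ways together, is 0.134 h, short against 15 h, and this flask's end is thermodynamic control. For the neighbour with 0.012 M of substrate, the resting share again gives 17.6% of the charge; the computed flask holds 16.9% target and 83.1% isomer of the product.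

Readings and results come from a simulation for an exercise, noise included.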